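Millimolar is the wrong unit for this flask: I count every species as a fraction of the Qa charged, so that charge and time enter the reckoning as their product.

    Qd + Qc → Qe (k1 = 3.2 M⁻¹ min⁻¹, Ea1 = 66.0 kJ mol⁻¹)
    Qa + Qb ⇌ Qd + Qc (K2 = 3.4, k2 = 1.4 M⁻¹ min⁻¹, Ea2 = 81.0 kJ mol⁻¹, ΔH2 = 0 kJ mol⁻¹)
    (constants at 80 °C)

the same everywhere: Qa 20 mM; Qb 0.950 equiv; time 20 min

| run | temperature |
|---|---|
| noon | 80 °C |
| autumn | 130 °C |
| dusk | 105 °C |
| midnight | 55 °C |

- all constants are for 80 °C and move with temperature by the activation energies and enthalpies

1. the flask that comes out highest in share of Qd in all that became Qd or Qe, or "all alike" when all lie within 1.5 percentage points (noon / autumn / dusk / midnight / all alike)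
2. share of Qd in all that became Qd or Qe, noon
3. share of Qd in all that became Qd or Qe, autumn
4. share of Qd in all that became Qd or Qe, dusk
5. share of Qd in all that became Qd or Qe, midnight

The reversible step makes Qd and Qc in equal fractions and the drain to Qe removes them in equal fractions, so the two stay equal. I freeze Qa at its charge and Qb at 0.950 equiv and leave out the back step (the initial-rate approximation). Qd then grows with time and Qe with its cube, and Qe over Qd equals both rate constants, times the equivalents of Qb, times the square of charge and time, over 3. With the constants moved by their activation energies, that ratio comes to 0.00501 at midnight, 0.227 at noon, 6.21 at dusk and 113 in autumn. This is the drain number: Qe per Qd while Qa and Qb hold at their charge.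

The share of Qd is then 1 over 1 plus that number, so I reckon 99.5% for midnight and 81.5% for noon. For dusk and autumn the number is more than 1, the freeze is past its use, and I commit to no figure. I do commit to midnight as highest, since its number is the smallest.

The forecast names midnight, with 85% for noon, 7.3% for autumn, 33% for dusk and 99.5% for midnight, on the ground that Qe “barely registers while little Qd and Qc have built up”. Its noon figure is higher than mine.

The simulation gives midnight as highest, with 85.2% for noon, 9.16% for autumn, 33.0% for dusk and 99.5% for midnight, so the forecast holds on each within its tolerance.

The autumn drain number of 113 warned that the freeze would fail, and in the autumn flask Qa stands at 10.5% of its charge after 20.0 min. At 1.08 min the autumn flask, each step taken net, makes Qd 1.46 times faster than it uses it up, but at the asked time the same ratio is 0.473, so Qd is then made more slowly than it is used up.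

The autumn neighbour with 8.0 mM of Qa has the drain number 18.1. With equivalents and temperature held, its fractions are those of autumn itself at 8.00 min, earlier than the half-time reading, whose Qd and Qe give a share of 17.7%, so I expect a share above that. The simulation gives 21.7% for that neighbour.

(The rate constants stand for no real mixture; what happens was integrated by code.)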